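**Plan**

1. Cuts: the aryl C–Br bond; the C=CHBr unit back to a ring C=O; then, in one stroke, the two ring bonds that hold the CH2–CH2 unit (CH2–C(quaternary) and CH2–C(=O)); last, an α-C–CH3 and a C–B bond of a lactone.
2. Enabling feature: the phenol oxygen is ortho to the quaternary carbon, so O, two arene carbons, the quaternary carbon, the CHMe carbon and the carbonyl carbon close a six-membered dihydrocoumarin lactone. In that ring the quaternary carbon is a benzylic radical site (C4), the carbonyl carbon is an aryl-ester acyl (C2) 1,3 to it, and the phenoxide is a built-in leaving group.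
3. Forward order: arene and lactone ring are bought as 4,7-dimethylcoumarin; boron, then methyl, are put on the lactone. Radical addition to benzyl acrylate followed by enolate acylation builds the cyclopentanone while the lactone ring opens (the acrylate ester is an activating group, lost as CO2 one step later). C=O then becomes C=CBr2 and (Z)-C=CHBr, and the arene is brominated last; no protecting groups are used.
4. Stereochemistry: a chiral copper catalyst sets the boron-bearing carbon; this directs the C3 methyl anti and is then erased as a radical. The C3 methyl directs the acrylate anti at C4, which gives the quaternary centre and the cis aryl/methyl relation. The Z geometry comes from removal of the less hindered vinylic bromine.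

Key step: step 4

Assumption: the (R,R) antipode of the bisphosphine in step 1 is taken to deliver the (4S) boronate; if the sense proves to be the reverse, the (S,S) ligand is used and nothing else changes.

**Route**

Step 1
Reactants: 1 4,7-dimethyl-2H-chromen-2-one (4,7-dimethylcoumarin)
Product: 2 (4S)-4,7-dimethyl-4-(4,4,5,5-tetramethyl-1,3,2-dioxaborolan-2-yl)-3,4-dihydro-2H-chromen-2-one
Conditions: B2pin2 (1.1 equiv), CuCl (5 mol %), NaOt-Bu (8 mol %), (R,R)-2,3-bis(tert-butylmethylphosphino)quinoxaline (6 mol %), t-BuOH (2 equiv), THF, rt
Reagents that add atoms: bis(pinacolato)diboron, CC1(C)OB(OC1(C)C)B1OC(C)(C)C(C)(C)O1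
Why: Copper-catalysed enantioselective conjugate borylation of a β,β-disubstituted unsaturated ester: the bisphosphine-bound boryl copper (monovalent copper) delivers boron to C4 from one face of the coumarin, which sets the benzylic C–B stereocentre, and the hindered alcohol protonates the copper enolate without opening the aryl lactone.

Step 2
Reactants: 2 (4S)-4,7-dimethyl-4-(pinacolboryl)-3,4-dihydro-2H-chromen-2-one
Product: 3 (3R,4S)-3,4,7-trimethyl-4-(4,4,5,5-tetramethyl-1,3,2-dioxaborolan-2-yl)-3,4-dihydro-2H-chromen-2-one
Conditions: LiN(i-Pr)2 (1.05 equiv), THF, −78 °C; MeI (1.2 equiv), −78 to −40 °C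
Reagents that add atoms: iodomethane, CI
Why: Lactone enolate alkylation: the C–B bond on the neighbouring quaternary carbon stands perpendicular to the enolate plane (as for β-silyl enolates) and iodomethane attacks the face away from boron, so the C3 methyl ends up trans to boron and carries the chirality on.

Step 3
Reactants: 3 (3R,4S)-3,4,7-trimethyl-4-(pinacolboryl)-3,4-dihydro-2H-chromen-2-one
Product: 4 potassium trifluoro[(3R,4S)-3,4,7-trimethyl-2-oxo-3,4-dihydro-2H-chromen-4-yl]borate
Conditions: KHF2 (4.5 M aq., 4 equiv), MeOH, rt
Reagents that add atoms: potassium hydrogen difluoride, [K+].F[H-]F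
Why: Standard exchange of a pinacol boronic ester for a trifluoroborate, which touches neither stereocentre and gives a salt that is easily oxidised to the benzylic radical.

Step 4
Reactants: 4 potassium trifluoro[(3R,4S)-3,4,7-trimethyl-2-oxo-3,4-dihydro-2H-chromen-4-yl]borate; 5 benzyl prop-2-enoate (benzyl acrylate)
Product: 8 benzyl (3R,4R)-4-(2-hydroxy-4-methylphenyl)-3,4-dimethyl-2-oxocyclopentane-1-carboxylate, via lactone radical 6 (not isolated), via potassium ester enolate 7 (not isolated)
Conditions: 5 (3 equiv), 4CzIPN (3 mol %), dry DMSO, 450 nm LED, 25 °C; aq. NaH2PO4 work-up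
Reagents that add atoms: none
Why: Proposed new method: the excited organic photocatalyst oxidises the tertiary benzylic trifluoroborate to radical 6, which adds to the acrylate β-carbon (Giese addition); the mildly reducing photocatalyst radical anion then returns an electron to the α-ester radical, but not to the benzylic radical, to give ester enolate 7, which attacks the aryl-ester carbonyl of the lactone and expels the phenoxide. The closest known reaction types are the photoredox Giese reaction of alkyltrifluoroborates and deboronative radical addition–polar cyclisation cascades in which the enolate is trapped by an internal alkyl halide; here the trap is an acyl group, as in a Dieckmann condensation. The cyclopentanone closes by a 5-exo-trig attack of the enolate carbon on C=O through a bridged oxabicyclo[3.2.1]octane alkoxide, and the six-membered lactone opens in the same event to free the phenol. The quaternary centre is controlled by the C3 methyl of the ring radical, which sits pseudo-axial to avoid the in-plane C4 methyl so that the acrylate adds to the opposite face, and after ring opening this is the cis aryl/methyl cyclopentane; the ester-bearing carbon forms without control and is removed in step 5. The step needs acylation of the enolate to outrun its protonation and needs C3–H to stay untouched, which the aprotic medium, the activated aryl ester held in a ring and the base-free, regiospecific generation of the enolate by electron transfer should secure. The BF3 set free should bind the product keto ester enolate and phenoxide and keep them from adding to excess acrylate until work-up.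

Step 5
Reactants: 8 benzyl (3R,4R)-4-(2-hydroxy-4-methylphenyl)-3,4-dimethyl-2-oxocyclopentane-1-carboxylate
Product: 10 (2R,3R)-3-(2-hydroxy-4-methylphenyl)-2,3-dimethylcyclopentan-1-one, via keto acid 9 (not isolated)
Conditions: H2 (1 atm), Pd/C (10 wt %), EtOAc, rt; then 45 °C
Reagents that add atoms: none
Why: Hydrogenolysis of the benzyl ester and thermal decarboxylation of the β-keto acid, which loses CO2 through the enol on the carboxyl side under neutral conditions, so the methyl-bearing α-carbon is not enolised.

Step 6
Reactants: 10 (2R,3R)-3-(2-hydroxy-4-methylphenyl)-2,3-dimethylcyclopentan-1-one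
Product: 11 2-[(1R,2R)-3-(dibromomethylidene)-1,2-dimethylcyclopentyl]-5-methylphenol
Conditions: CBr4 (2 equiv), PPh3 (4 equiv), toluene, 80 °C
Reagents that add atoms: carbon tetrabromide, BrC(Br)(Br)Br
Why: Ramirez dibromo-olefination (Wittig type, the first stage of a Corey–Fuchs sequence): the ylide Ph3P=CBr2 is non-basic, so the stereocentre next to the carbonyl should survive, and a free phenol is tolerated.

Step 7
Reactants: 11 2-[(1R,2R)-3-(dibromomethylidene)-1,2-dimethylcyclopentyl]-5-methylphenol
Product: 12 2-[(1R,2R,3Z)-3-(bromomethylidene)-1,2-dimethylcyclopentyl]-5-methylphenol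
Conditions: Bu3SnH (1.1 equiv), Pd(PPh3)4 (5 mol %), toluene, rt
Reagents that add atoms: none
Why: Palladium-catalysed hydrogenolysis of a 1,1-dibromoalkene with a tin hydride: zerovalent palladium inserts into the C–Br bond cis to the ring CH2, the less hindered of the two, and hydride transfer with retention leaves the bromine cis to the CHMe carbon, which is the Z alkene.

Step 8
Reactants: 12 2-[(1R,2R,3Z)-3-(bromomethylidene)-1,2-dimethylcyclopentyl]-5-methylphenol
Product: 13 4-bromo-2-[(1R,2R,3Z)-3-(bromomethylidene)-1,2-dimethylcyclopentyl]-5-methylphenol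
Conditions: NBS (1.0 equiv), MeCN, −20 °C
Reagents that add atoms: N-bromosuccinimide, O=C1CCC(=O)N1Br
Why: Electrophilic aromatic bromination para to the hydroxyl group, the most activated open position; the vinyl bromide is a deactivated alkene and should not compete at low temperature.

**Compound list**

1 | 4,7-dimethyl-2H-chromen-2-one | Cc1ccc2c(c1)OC(=O)C=C2C | starting material
2 | (4S)-4,7-dimethyl-4-(4,4,5,5-tetramethyl-1,3,2-dioxaborolan-2-yl)-3,4-dihydro-2H-chromen-2-one | Cc1ccc2c(c1)OC(=O)C[C@@]2(C)B3OC(C)(C)C(C)(C)O3 | intermediate
3 | (3R,4S)-3,4,7-trimethyl-4-(4,4,5,5-tetramethyl-1,3,2-dioxaborolan-2-yl)-3,4-dihydro-2H-chromen-2-one (methyl trans to boron) | Cc1ccc2c(c1)OC(=O)[C@H](C)[C@@]2(C)B3OC(C)(C)C(C)(C)O3 | intermediate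
4 | potassium trifluoro[(3R,4S)-3,4,7-trimethyl-2-oxo-3,4-dihydro-2H-chromen-4-yl]borate | Cc1ccc2c(c1)OC(=O)[C@H](C)[C@@]2(C)[B-](F)(F)F.[K+] | intermediate
5 | benzyl prop-2-enoate | C=CC(=O)OCc1ccccc1 | starting material
6 | (3R)-3,4,7-trimethyl-2-oxo-3,4-dihydro-2H-chromen-4-yl radical | Cc1ccc2c(c1)OC(=O)[C@H](C)[C]2C | intermediate (not isolated)
7 | potassium enolate of benzyl 3-[(3R,4R)-3,4,7-trimethyl-2-oxo-3,4-dihydro-2H-chromen-4-yl]propanoate | Cc1ccc2c(c1)OC(=O)[C@H](C)[C@@]2(C)CC=C([O-])OCc3ccccc3.[K+] | intermediate (not isolated)
8 | benzyl (3R,4R)-4-(2-hydroxy-4-methylphenyl)-3,4-dimethyl-2-oxocyclopentane-1-carboxylate (C1 epimers and enol; aryl and C3 methyl cis) | Cc1cc(O)c([C@]2(C)CC(C(=O)OCc3ccccc3)C(=O)[C@@H]2C)cc1 | intermediate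
9 | (3R,4R)-4-(2-hydroxy-4-methylphenyl)-3,4-dimethyl-2-oxocyclopentane-1-carboxylic acid | Cc1cc(O)c([C@]2(C)CC(C(=O)O)C(=O)[C@@H]2C)cc1 | intermediate (not isolated)
10 | (2R,3R)-3-(2-hydroxy-4-methylphenyl)-2,3-dimethylcyclopentan-1-one | Cc1cc(O)c([C@]2(C)CCC(=O)[C@@H]2C)cc1 | intermediate
11 | 2-[(1R,2R)-3-(dibromomethylidene)-1,2-dimethylcyclopentyl]-5-methylphenol | Cc1cc(O)c([C@]2(C)CCC(=C(Br)Br)[C@@H]2C)cc1 | intermediate
12 | 2-[(1R,2R,3Z)-3-(bromomethylidene)-1,2-dimethylcyclopentyl]-5-methylphenol | Cc1cc(O)c([C@]2(C)CC/C(=C/Br)[C@@H]2C)cc1 | intermediate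
13 | 4-bromo-2-[(1R,2R,3Z)-3-(bromomethylidene)-1,2-dimethylcyclopentyl]-5-methylphenol | Cc1cc(O)c([C@]2(C)CC/C(=C/Br)[C@@H]2C)cc1Br | target

**Step count**

Total steps: 8. Longest linear sequence: 8.

**Steps most likely to fail**

Step 4. The ester enolate may be protonated before it acylates the lactone, the product enolate may add to excess acrylate, or the acrylate may oligomerise.

Step 7. The two C–Br bonds may not be told apart well enough in the oxidative addition, and over-reduction may follow. The fallback sets out from 10. Boron-Wittig olefination with the lithium salt of bis(pinacolboryl)methane (from CH2(Bpin)2 and lithium tetramethylpiperidide, one extra equivalent for the phenol) should give the alkenyl boronate 2-[(1R,2S,3E)-1,2-dimethyl-3-[(4,4,5,5-tetramethyl-1,3,2-dioxaborolan-2-yl)methylidene]cyclopentyl]-5-methylphenol F1, with boron away from the bulkier CHMe side. Bromine (2 equiv, −78 °C) followed by NaOMe then brominates the arene para to OH and replaces boron by bromine with inversion of the alkene geometry (anti addition, anti elimination). The fallback returns to the route at 13.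

Step 1. The alkoxide co-catalyst may open the aryl lactone, and face selectivity on the cyclic substrate may be low. The fallback sets out from 1. Ring opening with aqueous NaOH and double benzylation (BnBr, K2CO3, DMF) gives the acyclic ester benzyl (2Z)-3-[2-(benzyloxy)-4-methylphenyl]but-2-enoate F2. The same copper-catalysed asymmetric borylation, here on an acyclic β-aryl-β-methyl enoate, gives benzyl (3S)-3-[2-(benzyloxy)-4-methylphenyl]-3-(4,4,5,5-tetramethyl-1,3,2-dioxaborolan-2-yl)butanoate F3. Hydrogenolysis (H2, Pd/C) removes both benzyl groups to the hydroxy acid (3S)-3-(2-hydroxy-4-methylphenyl)-3-(4,4,5,5-tetramethyl-1,3,2-dioxaborolan-2-yl)butanoic acid F4, which should lactonise on standing or with a trace of acid. The fallback returns to the route at 2.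

**Further compounds**

F1 | step 7 | 2-[(1R,2S,3E)-1,2-dimethyl-3-[(4,4,5,5-tetramethyl-1,3,2-dioxaborolan-2-yl)methylidene]cyclopentyl]-5-methylphenol | Cc1cc(O)c([C@]2(C)CC/C(=C\B3OC(C)(C)C(C)(C)O3)[C@@H]2C)cc1
F2 | step 1 | benzyl (2Z)-3-[2-(benzyloxy)-4-methylphenyl]but-2-enoate | Cc1ccc(c(OCc2ccccc2)c1)/C(C)=C\C(=O)OCc3ccccc3
F3 | step 1 | benzyl (3S)-3-[2-(benzyloxy)-4-methylphenyl]-3-(4,4,5,5-tetramethyl-1,3,2-dioxaborolan-2-yl)butanoate | Cc1ccc(c(OCc2ccccc2)c1)[C@@](C)(CC(=O)OCc3ccccc3)B4OC(C)(C)C(C)(C)O4
F4 | step 1 | (3S)-3-(2-hydroxy-4-methylphenyl)-3-(4,4,5,5-tetramethyl-1,3,2-dioxaborolan-2-yl)butanoic acid | Cc1ccc(c(O)c1)[C@@](C)(CC(=O)O)B2OC(C)(C)C(C)(C)O2
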